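A direct plan would make diallyl 3-butylglutarate A1, a prochiral diester, by classical malonate chemistry, desymmetrise it with a lipase to the half-ester A2, and reduce and lactonise this to (4R)-4-butyloxan-2-one A3 as the carrier of the stereocentre.
It would then lengthen the two arms one after the other by partial reduction, methoxymethylene Wittig reaction, sulfonate activation, copper-catalysed Grignard coupling and acetalisation to the acetal A4, and finish by B-alkyl Suzuki coupling with methyl 2-(5-bromofuran-2-yl)acetate A5 and acid hydrolysis of the acetal.
Weak point 1, the enzymatic differentiation of the two ester arms: the only stereocentre would rest on one enzyme–substrate match for a flexible 3-alkylglutarate, and the later intermediates are expected to be oils, so a deficit in ee could not be corrected.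
Weak point 2, the run from A2 to A4: six operations of reduction, masking and activation would build only two C–C bonds, and would be needed only because the aldehyde is carried in masked form from the start.
Weak point 3, the late union and unmasking: the Suzuki coupling would put the unstable bromofuran A5 with its acidic CH2 group into warm aqueous base, and the last step would put aqueous acid on a 2,5-dialkylfuran.

Retrosynthetic overview
Locants: side chain C1–C11 (C1 on the furan, C8 the methine, C11 the aldehyde carbon); furan O1′, C2′ (bearing CH2CO2Me) to C5′ (bearing C1). The feature used is that all three arms of C8 begin CH2–CH2, and that the C9–C11 arm is a vinyl group plus CO and H2.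
C10–C11 is cut first (hydroformylation as the last step, aldehyde never masked); C8 thereby becomes an allylic methine, and C7–C8 is cut next: a copper-catalysed enantioselective SN2′ alkylation of (E)-1-bromohept-2-ene sets C8 while it joins butyl, vinyl and chain.
The furan, the only ring, is not brought in as a halofuran: it is closed late from an open chain (C1–C2 by acetylide alkylation, C2′–CH2 by malonate homologation, O1′–C5′ by 5-exo-dig cycloisomerisation of a 3-oxo-6-ynoate), after the stereocentre exists.
The weak steps are avoided by design: the stereocentre comes from catalyst-controlled C–C bond formation with either ligand antipode available, no protecting group or redox correction is used, and neither a base-sensitive bromofuran nor an acid unmasking appears at the end.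

Key step: step 2

Remark on the chemistry (assumption): the ligand antipode that gives the 3R product in step 2 is to be fixed by the first assay of 5; the route is written for that antipode.

Step 1
Reactants: 1 (E)-hept-2-en-1-ol
Product: 2 (E)-1-bromohept-2-ene
Conditions: PBr3 (0.4 equiv), Et2O, −10 → 0 °C, 1 h; used at once
Reagents that add atoms: phosphorus tribromide, BrP(Br)Br
Why: Bromination of a primary allylic alcohol with PBr3 (SN2 displacement of the bromophosphite) at low temperature should keep the E geometry and avoid allylic transposition, giving the linear bromide that the SN2′ step needs.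

Step 2
Reactants: 2 (E)-1-bromohept-2-ene; 3 1-bromo-6-chlorohexane
Product: 5 (3R)-3-butyl-9-chloronon-1-ene, via 6-chlorohexylmagnesium bromide 4 (not isolated)
Conditions: 3 (1.3 equiv), Mg turnings, Et2O, rt → reflux; then CuBr·SMe2 (1 mol%), Taniaphos [1-(α-dimethylamino-2-diphenylphosphinobenzyl)-2-diphenylphosphinoferrocene, one antipode] (1.2 mol%), CH2Cl2, −78 °C, 2 added over 1 h, 12 h; MeOH quench; ee of 5 to be assayed by chiral GC
Reagents that add atoms: none
Why: Magnesium inserts into the C–Br bond of 3 only, and the Grignard reagent 4 transmetalates to a chiral diphosphine complex of monovalent copper; this cuprate adds to the allylic bromide 2 by anti SN2′ oxidative addition to a σ-allyl complex of trivalent copper bound at C3, and reductive elimination there should be faster than σ–π–σ equilibration to the linear isomer. The closest known reaction type is the copper-catalysed enantioselective allylic alkylation of linear aliphatic (E)-allyl bromides with primary alkyl Grignard reagents under ferrocenyl diphosphine ligands. No ring is closed. The new stereocentre (C3 of 5, the later C8) is set under catalyst control: the ligand selects one enantiotopic face of the E-alkene, so the E purity of 2 and the ligand antipode decide the sense and the level of induction. The step needs SN2′ over SN2 selectivity, which the bromide leaving group, CH2Cl2, −78 °C and slow addition of 2 secure, and chemoselectivity for C–Br over C–Cl, which the inert primary chloride secures. In one operation it joins butyl, vinyl and chain at C8 and leaves both the chloride handle for the furan arm and the vinyl group that becomes C9–C11.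

Step 3
Reactants: 5 (3R)-3-butyl-9-chloronon-1-ene; 6 pent-4-ynoic acid
Product: 9 (12R)-12-butyltetradec-13-en-4-ynoic acid, via dilithiated pent-4-ynoic acid 7 (not isolated), via (3R)-3-butyl-9-iodonon-1-ene 8 (not isolated)
Conditions: 6 (1.5 equiv), n-BuLi (3.0 equiv), THF, −78 → 0 °C; DMPU (THF–DMPU 3:1); then 5, NaI (1.0 equiv), 0 → 50 °C, 24 h; 1 M aq HCl
Reagents that add atoms: none
Why: Acetylide alkylation (SN2): the sp carbanion of dianion 7 is far more nucleophilic than its carboxylate, Finkelstein exchange in the flask turns the dormant chloride into iodide 8 as the reactive electrophile, and the stereocentre lies six carbons from the reacting site.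

Step 4
Reactants: 9 (12R)-12-butyltetradec-13-en-4-ynoic acid; 10 potassium methyl malonate
Product: 12 methyl (14R)-14-butyl-3-oxohexadec-15-en-6-ynoate, via acyl imidazolide 11 (not isolated)
Conditions: CDI (1.2 equiv), THF, rt, 2 h; then 10 (2.0 equiv) premixed with MgCl2 (2.0 equiv) in THF, 45 °C, 16 h; 1 M aq HCl
Reagents that add atoms: none
Why: Masamune–Brooks homologation: the acyl imidazolide acylates the magnesium enolate of the malonate half ester and loss of CO2 gives the β-keto ester (C2′–CH2 bond) under near-neutral conditions that leave alkyne, alkene and stereocentre alone.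

Step 5
Reactants: 12 methyl (14R)-14-butyl-3-oxohexadec-15-en-6-ynoate
Product: 14 methyl 2-{5-[(8R)-8-butyldec-9-en-1-yl]furan-2-yl}acetate, via 5-alkylidene-4,5-dihydrofuran 13 (not isolated)
Conditions: (Ph3P)AuCl (2 mol%), AgOTf (2 mol%), toluene, rt, 2 h; then TsOH·H2O (5 mol%), 50 °C, 1 h; Et3N quench; neutral silica
Reagents that add atoms: none
Why: Gold-catalysed cycloisomerisation of an alk-4-yn-1-one: the ketone oxygen attacks the alkyne activated by cationic monovalent gold in the 5-exo-dig mode (O1′–C5′ bond), protodeauration gives enol ether 13, and the acid moves the exocyclic double bond into the ring to give the aromatic furan, while the internal alkyne disfavours Conia-ene carbocyclisation and the terminal alkene is not activated.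

Step 6
Reactants: 14 methyl 2-{5-[(8R)-8-butyldec-9-en-1-yl]furan-2-yl}acetate
Product: 15 methyl 2-{5-[(8R)-8-butyl-11-oxoundecyl]furan-2-yl}acetate (target)
Conditions: Rh(acac)(CO)2 (1 mol%), Xantphos (2 mol%), CO/H2 (1:1, 10 bar), toluene, 70 °C, 16 h
Reagents that add atoms: carbon monoxide, [C-]#[O+]
Why: Hydroformylation: with the wide-bite-angle diphosphine the rhodium hydride adds to the vinyl group with the metal at the terminal carbon (the branched allylic C8 reinforces the linear preference), CO insertion and hydrogenolysis add C11 as the aldehyde under neutral conditions, and the non-isomerising catalyst should leave the C8–H stereocentre, the furan and the ester untouched.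

Compound list
1 | (E)-hept-2-en-1-ol | CCCC/C=C/CO | starting material
2 | (E)-1-bromohept-2-ene | CCCC/C=C/CBr | intermediate
3 | 1-bromo-6-chlorohexane | ClCCCCCCBr | starting material
4 | 6-chlorohexylmagnesium bromide | ClCCCCCC[Mg]Br | intermediate
5 | (3R)-3-butyl-9-chloronon-1-ene | CCCC[C@@H](C=C)CCCCCCCl | intermediate
6 | pent-4-ynoic acid | C#CCCC(=O)O | starting material
7 | dilithiated pent-4-ynoic acid (lithium 5-lithiopent-4-ynoate) | [Li]C#CCCC(=O)O[Li] | intermediate
8 | (3R)-3-butyl-9-iodonon-1-ene | CCCC[C@@H](C=C)CCCCCCI | intermediate
9 | (12R)-12-butyltetradec-13-en-4-ynoic acid | CCCC[C@@H](C=C)CCCCCCC#CCCC(=O)O | intermediate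
10 | potassium methyl malonate (potassium 3-methoxy-3-oxopropanoate) | COC(=O)CC(=O)[O-].[K+] | starting material
11 | (12R)-12-butyl-1-(1H-imidazol-1-yl)tetradec-13-en-4-yn-1-one (acyl imidazolide) | CCCC[C@@H](C=C)CCCCCCC#CCCC(=O)n1ccnc1 | intermediate
12 | methyl (14R)-14-butyl-3-oxohexadec-15-en-6-ynoate | CCCC[C@@H](C=C)CCCCCCC#CCCC(=O)CC(=O)OC | intermediate
13 | methyl 2-{(5Z)-5-[(8R)-8-butyldec-9-en-1-ylidene]-4,5-dihydrofuran-2-yl}acetate | COC(=O)CC1=CC/C(=C/CCCCCC[C@@H](CCCC)C=C)O1 | intermediate
14 | methyl 2-{5-[(8R)-8-butyldec-9-en-1-yl]furan-2-yl}acetate | CCCC[C@@H](C=C)CCCCCCCc1ccc(CC(=O)OC)o1 | intermediate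
15 | methyl 2-{5-[(8R)-8-butyl-11-oxoundecyl]furan-2-yl}acetate | CCCC[C@@H](CCC=O)CCCCCCCc1ccc(CC(=O)OC)o1 | target

Total step count: 6. Longest linear sequence: 6 (1 → 2 → 5 → 9 → 12 → 14 → 15).

Steps most likely to fail

Step 2 (enantioselective SN2′ alkylation). What may go wrong is erosion of enantioselectivity, or leakage to the linear SN2 product, with the long functionalised Grignard reagent. The fallback replaces catalyst control by a reagent-controlled, stereospecific 1,2-metallate rearrangement. Setting out from 3, the Grignard reagent 4 would be borylated with 2-isopropoxy-4,4,5,5-tetramethyl-1,3,2-dioxaborolane to 2-(6-chlorohexyl)-4,4,5,5-tetramethyl-1,3,2-dioxaborolane F1. Pentyl N,N-diisopropylcarbamate F2 (from pentan-1-ol and N,N-diisopropylcarbamoyl chloride) would be lithiated with s-BuLi and the sparteine antipode that leads to the 5R boronic ester (Et2O, −78 °C), trapped with F1 and warmed, so that the 1,2-shift gives 2-[(5R)-11-chloroundecan-5-yl]-4,4,5,5-tetramethyl-1,3,2-dioxaborolane F3. Zweifel olefination (vinylmagnesium bromide, then I2, then NaOMe) would replace boron by vinyl with retention and come back to the route at 5.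

Step 5 (gold-catalysed cycloisomerisation). What may go wrong is diversion of the β-keto ester to carbocyclisation at C2 of the ester, or stalling at the exocyclic enol ether. The fallback closes the O1′–C5′ bond before the β-keto ester exists. Setting out from 9, 5-exo-dig lactonisation of the alkynoic acid (AuCl cat., K2CO3, MeCN, rt) would give (5Z)-5-[(8R)-8-butyldec-9-en-1-ylidene]oxolan-2-one F4. Claisen-type acylation of the lithium enolate of methyl acetate (LiN(i-Pr)2, methyl acetate, THF, −78 °C, 2.2 equiv) by this enol lactone would open the ring to the 1,4-diketone methyl (14R)-14-butyl-3,6-dioxohexadec-15-enoate F5. Paal–Knorr cyclodehydration (TsOH·H2O cat., toluene, 60 °C) would come back to the route at 14.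

Step 3 (acetylide alkylation). What may go wrong is slow displacement at the primary chloride, with elimination of the iodide by the basic dianion. The fallback reverses the polarity of the C1–C2 bond. Methyl 5-bromopent-4-ynoate F6 would be made from methyl pent-4-ynoate (NBS, AgNO3 cat., acetone). Setting out from 5, the chloride would be turned into [(7R)-7-butylnon-8-en-1-yl]magnesium chloride F7 (Mg, THF, reflux) and coupled with F6 under copper catalysis (CuCl2 3 mol%, THF, 0 °C) to methyl (12R)-12-butyltetradec-13-en-4-ynoate F8. Saponification (LiOH, THF–H2O) would come back to the route at 9.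

Further compounds
F1 | step 2 | 2-(6-chlorohexyl)-4,4,5,5-tetramethyl-1,3,2-dioxaborolane | ClCCCCCCB1OC(C)(C)C(C)(C)O1
F2 | step 2 | pentyl N,N-diisopropylcarbamate | CCCCCOC(=O)N(C(C)C)C(C)C
F3 | step 2 | 2-[(5R)-11-chloroundecan-5-yl]-4,4,5,5-tetramethyl-1,3,2-dioxaborolane | CCCC[C@@H](B1OC(C)(C)C(C)(C)O1)CCCCCCCl
F4 | step 5 | (5Z)-5-[(8R)-8-butyldec-9-en-1-ylidene]oxolan-2-one | O=C1CC/C(=C/CCCCCC[C@@H](CCCC)C=C)O1
F5 | step 5 | methyl (14R)-14-butyl-3,6-dioxohexadec-15-enoate | CCCC[C@@H](C=C)CCCCCCCC(=O)CCC(=O)CC(=O)OC
F6 | step 3 | methyl 5-bromopent-4-ynoate | BrC#CCCC(=O)OC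
F7 | step 3 | [(7R)-7-butylnon-8-en-1-yl]magnesium chloride | CCCC[C@@H](C=C)CCCCCC[Mg]Cl
F8 | step 3 | methyl (12R)-12-butyltetradec-13-en-4-ynoate | CCCC[C@@H](C=C)CCCCCCC#CCCC(=O)OC
A1 | direct plan | diprop-2-en-1-yl 3-butylpentanedioate (diallyl 3-butylglutarate) | CCCCC(CC(=O)OCC=C)CC(=O)OCC=C
A2 | direct plan | (3S)-3-[2-oxo-2-(prop-2-en-1-yloxy)ethyl]heptanoic acid | CCCC[C@@H](CC(=O)O)CC(=O)OCC=C
A3 | direct plan | (4R)-4-butyloxan-2-one | CCCC[C@@H]1CCOC(=O)C1
A4 | direct plan | (8R)-8-butyl-11,11-dimethoxyundec-1-ene | CCCC[C@@H](CCC(OC)OC)CCCCCC=C
A5 | direct plan | methyl 2-(5-bromofuran-2-yl)acetate | COC(=O)Cc1ccc(Br)o1
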